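The ten-membered ring (C1–C10, briarane numbering) is opened at C6–C7. This bond lies inside the triad C16H2=C5–C6H(Cl)–C7H(O), which is the retron of a γ-chloroallyl-metal addition to an aldehyde. An intramolecular Nozaki–Hiyama–Kishi reaction closes the carbocycle, sets C6 and C7, keeps the chlorine and shifts the alkene into the C5 exomethylene in one operation. It also funnels an E/Z mixture of the chloroalkene into one diastereomer. The precursor is an open C7 aldehyde with a 1,3-dichloroallyl terminus. It is built from three fragments: a Birch-derived cyclohexenyl allylsilane, a β-chloroenal (aldol, C3–C4) and a chiral-pool dialdehyde (Hosomi–Sakurai, C9–C10). Oxidative lactonisation ends the route.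

Key step: step 19

Numbering: C1 quaternary C (Me-15), C2 OAc, C3 CH2, C4 OAc, C5 (=C16H2), C6 Cl, C7 lactone O, C8 OH, C9 OAc, C10 ring-fusion CH, C11 (=C20H2), C12, C13, C14 OAc, C17 CH(Me-18), C19 C=O. The target is 1R,2S,4R,6S,7R,8R,9S,10S,14S,17R.

Remark: all compounds derived from 6 are carried as C5=C6 E/Z mixtures, so that double bond is left undefined in their SMILES.

Assumption: the facial sense of the prolinol-ether auxiliary (step 11) and of (−)-Ipc2BCl (step 13) is taken as drawn. If either is opposite, the enantiomeric controller is used with no other change.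

**Fragment C4–C6/C16**

Step 1
Reactants: 1 2,2-dimethyl-1,3-dioxan-5-one
Product: 2 5-(chloromethylidene)-2,2-dimethyl-1,3-dioxane
Conditions: Ph3P+CH2Cl Cl−, NaHMDS, THF, −78 to 0 °C; then 1
Reagents that add atoms: (chloromethyl)triphenylphosphonium chloride, ClC[P+](c1ccccc1)(c1ccccc1)c1ccccc1.[Cl-]
Why: Wittig chloromethylenation of an unhindered symmetrical ketone, whose two identical arms mean no alkene isomers can arise here.

Step 2
Reactants: 2 5-(chloromethylidene)-2,2-dimethyl-1,3-dioxane
Product: 3 2-(chloromethylidene)propane-1,3-diol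
Conditions: 1 M HCl, THF, rt
Reagents that add atoms: none
Why: Acid-catalysed acetonide hydrolysis, to which the vinyl chloride is inert.

Step 3
Reactants: 3 2-(chloromethylidene)propane-1,3-diol
Product: 4 3-chloro-2-(hydroxymethyl)prop-2-enal (E/Z mixture)
Conditions: MnO2, CH2Cl2, rt
Reagents that add atoms: none
Why: MnO2 allylic oxidation should stop at the mono-aldehyde because the remaining alcohol then sits on an electron-poor enal, and the E/Z mixture from reaction at either arm is made irrelevant by step 19.

Step 4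
Reactants: 4 3-chloro-2-(hydroxymethyl)prop-2-enal
Product: 6 3-chloro-2-(chloromethyl)prop-2-enal (E/Z mixture), via mesylate 5 (not isolated)
Conditions: MsCl, Et3N, CH2Cl2, −30 °C; then LiCl, THF, 0 °C
Reagents that add atoms: lithium chloride, [Li+].[Cl-]; methanesulfonyl chloride, CS(=O)(=O)Cl (its atoms stay only in 5)
Why: Mesylation followed by SN2 displacement with chloride is the standard mild route to primary allylic chlorides and leaves the enal untouched.

**Fragment C7–C9/C17–C19**

Step 5
Reactants: 7 methyl (S)-3-hydroxy-2-methylpropanoate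
Product: 8 methyl (S)-3-(tert-butyldimethylsilyloxy)-2-methylpropanoate
Conditions: TBSCl, imidazole, CH2Cl2, rt
Reagents that add atoms: tert-butyldimethylsilyl chloride, CC(C)(C)[Si](C)(C)Cl
Why: Standard silylation of the primary alcohol, with C17 taken from the chiral pool and not touched.

Step 6
Reactants: 8 methyl (S)-3-(tert-butyldimethylsilyloxy)-2-methylpropanoate
Product: 10 (S)-3-[1-(tert-butyldimethylsilyloxy)propan-2-yl]penta-1,4-dien-3-ol, via vinyl ketone 9 (not isolated)
Conditions: CH2=CHMgBr (3.5 equiv), CeCl3, THF, −78 to 0 °C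
Reagents that add atoms: vinylmagnesium bromide, C=C[Mg]Br
Why: Double 1,2-addition of the cerium-modified Grignard reagent to the ester, in which CeCl3 suppresses enolisation (protecting C17) and 1,4-addition to 9, and two identical arms leave C8 non-stereogenic.

Step 7
Reactants: 10 (S)-3-[1-(tert-butyldimethylsilyloxy)propan-2-yl]penta-1,4-dien-3-ol
Product: 11 triethylsilyl ether of 10
Conditions: TESOTf, 2,6-lutidine, CH2Cl2, 0 °C
Reagents that add atoms: triethylsilyl triflate, CC[Si](CC)(CC)OS(=O)(=O)C(F)(F)F
Why: Silyl triflate with lutidine is the standard silylation for hindered tertiary alcohols.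

Step 8
Reactants: 11 triethylsilyl ether of 10
Product: 13 (S)-2-[1-(tert-butyldimethylsilyloxy)propan-2-yl]-2-(triethylsilyloxy)propanedial, via bis-ozonide 12 (not isolated)
Conditions: O3, CH2Cl2, −78 °C; Me2S, −78 °C to rt
Reagents that add atoms: ozone, [O-][O+]=O
Why: Ozonolysis with reductive work-up cleaves both vinyl groups, and the dialdehyde cannot enolise because C8 is fully substituted.

**Main line**

Step 9
Reactants: 14 5-bromo-2-methoxybenzoic acid; 15 (S)-2-(methoxymethyl)pyrrolidine
Product: 16 (S)-(5-bromo-2-methoxyphenyl)[2-(methoxymethyl)pyrrolidin-1-yl]methanone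
Conditions: EDCI·HCl, HOBt, iPr2NEt, CH2Cl2, rt
Reagents that add atoms: none
Why: Carbodiimide amide coupling attaches the chiral auxiliary.

Step 10
Reactants: 16 (S)-(5-bromo-2-methoxyphenyl)[2-(methoxymethyl)pyrrolidin-1-yl]methanone
Product: 17 (S)-{2-methoxy-5-[(trimethylsilyl)methyl]phenyl}[2-(methoxymethyl)pyrrolidin-1-yl]methanone
Conditions: Me3SiCH2MgCl, NiCl2(dppp) (5 mol %), THF, reflux
Reagents that add atoms: (trimethylsilyl)methylmagnesium chloride, C[Si](C)(C)C[Mg]Cl
Why: Kumada–Corriu coupling of an aryl bromide with a β-hydrogen-free Grignard reagent is a standard route to benzylsilanes and tolerates the tertiary amide.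

Step 11
Reactants: 17 (S)-{2-methoxy-5-[(trimethylsilyl)methyl]phenyl}[2-(methoxymethyl)pyrrolidin-1-yl]methanone
Product: 19 {(1R)-2-methoxy-1-methyl-5-[(trimethylsilyl)methyl]cyclohexa-2,5-dien-1-yl}[(2S)-2-(methoxymethyl)pyrrolidin-1-yl]methanone, via potassium amide enolate 18 (not isolated)
Conditions: K (2.2 equiv), NH3(l)/THF, t-BuOH (1 equiv), −78 °C; MeI, −78 °C
Reagents that add atoms: iodomethane, CI
Why: In this asymmetric Birch reduction–alkylation (prolinol-ether benzamide auxiliary) MeI attacks the chelated enolate 18 on the face not shielded by the methoxymethyl arm, which sets quaternary C1 while the benzylsilane becomes the C10=C11 allylsilane and the anisole oxygen a masked C14 ketone.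

Step 12
Reactants: 19 Birch product (1R)
Product: 20 1-{(1R)-2-methoxy-1-methyl-5-[(trimethylsilyl)methyl]cyclohexa-2,5-dien-1-yl}ethanone
Conditions: MeLi (2.5 equiv), Et2O, −78 to 0 °C; pH 7 buffer
Reagents that add atoms: methyllithium, [Li]C
Why: Organolithium addition to a tertiary amide gives a tetrahedral lithium alkoxide that collapses to the methyl ketone only on buffered work-up, so over-addition is avoided, the auxiliary is released and the enol ether survives.

Step 13
Reactants: 20 methyl ketone (1R); 6 3-chloro-2-(chloromethyl)prop-2-enal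
Product: 21 (3R)-5-chloro-4-(chloromethyl)-3-hydroxy-1-{(1R)-2-methoxy-1-methyl-5-[(trimethylsilyl)methyl]cyclohexa-2,5-dien-1-yl}pent-4-en-1-one (briarane 1R,4R)
Conditions: (−)-Ipc2BCl, Et3N, Et2O, 0 °C; 6, −78 to −20 °C; H2O2, MeOH, pH 7 buffer
Reagents that add atoms: none
Why: In this diisopinocampheylboron-mediated aldol reaction only the methyl side of 20 can enolise (C1 is quaternary), the enol borinate adds 1,2 to the enal through a cyclic transition state, and the Ipc ligands select the aldehyde face to set C4.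

Step 14
Reactants: 21 aldol adduct (1R,4R)
Product: 23 (2S)-2-[(1S,3R)-5-chloro-4-(chloromethyl)-1,3-dihydroxypent-4-en-1-yl]-2-methyl-4-[(trimethylsilyl)methyl]cyclohex-3-en-1-one, via syn-diol enol ether 22 (not isolated)
Conditions: Et2BOMe, NaBH4, THF/MeOH 4:1, −78 °C; MeOH azeotrope; then oxalic acid (cat.), THF/H2O, 0 °C
Reagents that add atoms: water, O
Why: In the Narasaka–Prasad reduction the six-membered boron chelate of the C4 alkoxide and C2 ketone takes external axial hydride to give the 2,4-syn diol (sets C2), and mild acid then hydrolyses the enol ether to the C14 ketone, which cannot conjugate because C1 is quaternary.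

Step 15
Reactants: 23 keto diol
Product: 24 (1S,2R)-2-[(1S,3R)-5-chloro-4-(chloromethyl)-1,3-dihydroxypent-4-en-1-yl]-2-methyl-4-[(trimethylsilyl)methyl]cyclohex-3-en-1-ol (briarane 1R,2S,4R,14S)
Conditions: Me4NBH(OAc)3, MeCN/AcOH, −30 °C
Reagents that add atoms: none
Why: In the Evans–Saksena reduction the C2 hydroxyl binds the borohydride and delivers hydride through a chair transition state, giving the 2,14-anti diol, which is the axial C14 alcohol cis to the C2 chain (sets C14).

Step 16
Reactants: 24 triol
Product: 25 2,4,14-triacetate of 24 (1R,2S,4R,14S)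
Conditions: Ac2O, Et3N, DMAP (cat.), CH2Cl2, 0 °C to rt
Reagents that add atoms: acetic anhydride, CC(=O)OC(C)=O
Why: DMAP-catalysed acetylation installs three of the four final acetates at once, with only catalytic DMAP used to spare the allylic chloride.

Step 17
Reactants: 25 allylsilane triacetate; 13 dialdehyde (1.5 equiv)
Product: 26 seco-aldehyde with free 9-OH (1R,2S,4R,8R,9S,10S,14S,17S; C11 exomethylene, 8-OTES, C7 formyl, 19-OTBS)
Conditions: BF3·OEt2, CH2Cl2, −78 °C
Reagents that add atoms: none
Why: In this Hosomi–Sakurai allylation (SE2′) C10 attacks axially on the face cis to Me-15 because the other face meets the C14 acetate in a syn-axial clash, the open antiperiplanar transition state of the E-type allylsilane gives the 9,10-syn relation, and only one of the two diastereotopic formyl groups offers the required face in a polar Felkin–Anh arrangement (C8–OTES anti to C10, C17 branch inside), so C8, C9 and C10 are set together while loss of silicon creates the C11 exomethylene.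

Step 18
Reactants: 26 seco-aldehyde with free 9-OH
Product: 27 2,4,9,14-tetraacetate seco-aldehyde (1R,2S,4R,8R,9S,10S,14S,17S)
Conditions: Ac2O, Et3N, DMAP (cat.), CH2Cl2, 0 °C
Reagents that add atoms: acetic anhydride, CC(=O)OC(C)=O
Why: Acetylation of the only free hydroxyl, with the remaining aldehyde unable to enolise because C8 is fully substituted.

Step 19
Reactants: 27 tetraacetate seco-aldehyde (C5=C6 E/Z mixture)
Product: 29 ten-membered chlorohydrin (6S,7R; 7-OH, 8-OTES, 19-OTBS, C5 and C11 exomethylenes; other centres as in 27), via allylchromium species 28 (not isolated)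
Conditions: CrCl2 (4 equiv), 4 Å MS, THF/DMF 4:1, rt, syringe-pump addition of 27 (final about 1 mM)
Reagents that add atoms: none
Why: Two single-electron transfers from Cr(II) to the primary allylic C16–Cl bond give the γ-chloroallylchromium(III) species 28, whose E and Z forms interconvert by 1,3-metallotropic shift faster than they add, so both geometrical isomers of 27 drain through the same lowest transition state. C6 then attacks the C7 aldehyde in an SE2′ sense through a six-membered Zimmerman–Traxler chair, which moves the double bond to C5=C16 and leaves the chlorine on C6. The closest known reactions are the Nozaki–Hiyama–Kishi allylation, its chromium-mediated variant with 1,3-dichloropropene that gives chlorohydrins, and NHK closures of ten-membered carbocycles from allylic halide aldehydes. The only ring closed is the carbocycle C1–C10, formed 10-exo-trig at the carbonyl group under pseudo-high dilution. The 6,7-anti relation follows from the chair with chlorine pseudo-equatorial (Cl trans to CH2Cr), and the C7 face is chosen by a polar Felkin–Anh arrangement at C8 (C8–OSiEt3 anti to incoming C6, bulky C9 branch inside, C17 outside), giving 6S,7R. The step needs metalation of only one C–Cl bond and survival of the product chloride: the vinylic C6–Cl bond is inert to Cr(II) without nickel, acetates and silyl ethers are tolerated, and the new hindered secondary allylic chloride is reduced far more slowly than the primary one when only a small excess of CrCl2 is present.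

Step 20
Reactants: 29 ten-membered chlorohydrin
Product: 30 7,8,19-triol (configurations unchanged)
Conditions: HF·pyridine, pyridine, THF, 0 °C to rt
Reagents that add atoms: none
Why: Buffered fluoride desilylation removes both silyl ethers while acetates and the allylic chloride persist.

Step 21
Reactants: 30 7,8,19-triol
Product: 32 target CNP0186618.1 (1R,2S,4R,6S,7R,8R,9S,10S,14S,17R), via lactol 31 (not isolated)
Conditions: TEMPO (0.2 equiv), PhI(OAc)2 (2.5 equiv), CH2Cl2, rt
Reagents that add atoms: none
Why: In this TEMPO/PhI(OAc)2 oxidative lactonisation of a 1,4-diol the primary C19 alcohol is oxidised selectively, the aldehyde is trapped by the C7 hydroxyl as lactol 31 and oxidised on to the γ-lactone, while the tertiary C8 alcohol is inert and no stereocentre is touched.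

**Compound list**

1 | 2,2-dimethyl-1,3-dioxan-5-one | CC1(C)OCC(=O)CO1 | starting material
2 | 5-(chloromethylidene)-2,2-dimethyl-1,3-dioxane | CC1(C)OCC(=CCl)CO1 | intermediate
3 | 2-(chloromethylidene)propane-1,3-diol | OCC(=CCl)CO | intermediate
4 | 3-chloro-2-(hydroxymethyl)prop-2-enal (E/Z) | O=CC(CO)=CCl | intermediate
5 | 2-(chloromethylidene)-3-oxopropyl methanesulfonate (E/Z, not isolated) | CS(=O)(=O)OCC(C=O)=CCl | intermediate
6 | 3-chloro-2-(chloromethyl)prop-2-enal (E/Z) | O=CC(CCl)=CCl | intermediate
7 | methyl (S)-3-hydroxy-2-methylpropanoate | COC(=O)[C@@H](C)CO | starting material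
8 | methyl (S)-3-(tert-butyldimethylsilyloxy)-2-methylpropanoate | COC(=O)[C@@H](C)CO[Si](C)(C)C(C)(C)C | intermediate
9 | (S)-5-(tert-butyldimethylsilyloxy)-4-methylpent-1-en-3-one (not isolated) | C=CC(=O)[C@@H](C)CO[Si](C)(C)C(C)(C)C | intermediate
10 | (S)-3-[1-(tert-butyldimethylsilyloxy)propan-2-yl]penta-1,4-dien-3-ol | C=CC(O)(C=C)[C@@H](C)CO[Si](C)(C)C(C)(C)C | intermediate
11 | triethylsilyl ether of 10 | C=CC(O[Si](CC)(CC)CC)(C=C)[C@@H](C)CO[Si](C)(C)C(C)(C)C | intermediate
12 | bis(1,2,4-trioxolane) from 11 (not isolated) | CC[Si](CC)(CC)OC(C1OCOO1)(C1OCOO1)[C@@H](C)CO[Si](C)(C)C(C)(C)C | intermediate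
13 | (S)-2-[1-(tert-butyldimethylsilyloxy)propan-2-yl]-2-(triethylsilyloxy)propanedial | O=CC(C=O)(O[Si](CC)(CC)CC)[C@@H](C)CO[Si](C)(C)C(C)(C)C | intermediate
14 | 5-bromo-2-methoxybenzoic acid | COc1ccc(Br)cc1C(=O)O | starting material
15 | (S)-2-(methoxymethyl)pyrrolidine | COC[C@@H]1CCCN1 | starting material
16 | bromo benzamide | COc1ccc(Br)cc1C(=O)N1CCC[C@H]1COC | intermediate
17 | benzylsilane benzamide | COc1ccc(C[Si](C)(C)C)cc1C(=O)N1CCC[C@H]1COC | intermediate
18 | potassium amide enolate (not isolated) | C[Si](C)(C)CC1=CC(=C([O-])N2CCC[C@H]2COC)C(OC)=CC1.[K+] | intermediate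
19 | Birch product (1R, auxiliary S) | C[Si](C)(C)CC1=C[C@@](C)(C(=O)N2CCC[C@H]2COC)C(OC)=CC1 | intermediate
20 | methyl ketone (1R) | C[Si](C)(C)CC1=C[C@@](C)(C(C)=O)C(OC)=CC1 | intermediate
21 | aldol adduct (1R,4R) | C[Si](C)(C)CC1=C[C@@](C)(C(=O)C[C@@H](O)C(CCl)=CCl)C(OC)=CC1 | intermediate
22 | 2,4-syn diol enol ether (not isolated) | C[Si](C)(C)CC1=C[C@@](C)([C@@H](O)C[C@@H](O)C(CCl)=CCl)C(OC)=CC1 | intermediate
23 | keto diol | C[Si](C)(C)CC1=C[C@@](C)([C@@H](O)C[C@@H](O)C(CCl)=CCl)C(=O)CC1 | intermediate
24 | 2,4,14-triol (1R,2S,4R,14S) | C[Si](C)(C)CC1=C[C@@](C)([C@@H](O)C[C@@H](O)C(CCl)=CCl)[C@@H](O)CC1 | intermediate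
25 | 2,4,14-triacetate allylsilane | C[Si](C)(C)CC1=C[C@@](C)([C@@H](OC(C)=O)C[C@@H](OC(C)=O)C(CCl)=CCl)[C@@H](OC(C)=O)CC1 | intermediate
26 | seco-aldehyde, 9-OH | C=C1CC[C@H](OC(C)=O)[C@](C)([C@@H](OC(C)=O)C[C@@H](OC(C)=O)C(CCl)=CCl)[C@H]1[C@@H]([C@@](O[Si](CC)(CC)CC)(C=O)[C@@H](C)CO[Si](C)(C)C(C)(C)C)O | intermediate
27 | seco-aldehyde tetraacetate | C=C1CC[C@H](OC(C)=O)[C@](C)([C@@H](OC(C)=O)C[C@@H](OC(C)=O)C(CCl)=CCl)[C@H]1[C@@H]([C@@](O[Si](CC)(CC)CC)(C=O)[C@@H](C)CO[Si](C)(C)C(C)(C)C)OC(C)=O | intermediate
28 | γ-chloroallylchromium(III) dichloride (not isolated) | C=C1CC[C@H](OC(C)=O)[C@](C)([C@@H](OC(C)=O)C[C@@H](OC(C)=O)C(C[Cr](Cl)Cl)=CCl)[C@H]1[C@@H]([C@@](O[Si](CC)(CC)CC)(C=O)[C@@H](C)CO[Si](C)(C)C(C)(C)C)OC(C)=O | intermediate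
29 | ten-membered chlorohydrin | C=C1CC[C@H](OC(C)=O)[C@]2(C)[C@@H](OC(C)=O)C[C@@H](OC(C)=O)C(=C)[C@H](Cl)[C@H](O)[C@@](O[Si](CC)(CC)CC)([C@@H](C)CO[Si](C)(C)C(C)(C)C)[C@@H](OC(C)=O)[C@@H]12 | intermediate
30 | 7,8,19-triol | C=C1CC[C@H](OC(C)=O)[C@]2(C)[C@@H](OC(C)=O)C[C@@H](OC(C)=O)C(=C)[C@H](Cl)[C@H](O)[C@@](O)([C@@H](C)CO)[C@@H](OC(C)=O)[C@@H]12 | intermediate
31 | C19 lactol (not isolated, C19 undefined) | C=C1CC[C@H](OC(C)=O)[C@]2(C)[C@@H](OC(C)=O)C[C@@H](OC(C)=O)C(=C)[C@H](Cl)[C@@H]3OC(O)[C@H](C)[C@@]3(O)[C@@H](OC(C)=O)[C@@H]12 | intermediate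
32 | CNP0186618.1 | C=C1CC[C@H](OC(C)=O)[C@]2(C)[C@@H](OC(C)=O)C[C@@H](OC(C)=O)C(=C)[C@H](Cl)[C@@H]3OC(=O)[C@H](C)[C@@]3(O)[C@@H](OC(C)=O)[C@@H]12 | target

Total step count: 21.
Longest linear sequence: 13 steps (steps 9–21, from 14).

**Steps most likely to fail**

1. Step 19. Oligomerisation may compete with closure of the strained ring. Chromium(II) may go on to reduce the freshly formed allylic chloride, followed by β-elimination, and the anti selectivity may erode. The fallback sets out from 27 and comes back at 29, and it replaces the reductive umpolung by an allylboration. The geometrical isomer of 27 with Cl trans to CH2Cl is separated. It is converted at high dilution by palladium-catalysed Miyaura-type allylic borylation (B2pin2) into the configurationally stable γ-chloroallyl pinacolboronate F1. F1 cyclises in the same flask through a closed chair transition state. No low-valent metal is present, and aqueous work-up should give 29.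

2. Step 17. Steric congestion may slow the addition, and the discrimination between the two formyl groups and their faces may be insufficient. The fallback sets out from 11 and comes back at 27, and it fixes C8 before the coupling.
   - Ozonolysis of 11 with NaBH4 work-up gives the 1,3-diol F2.
   - A group-selective mono-silylation (TESCl, amino-acid-derived imidazole catalyst) gives the mono-TES ether F3.
   - Dess–Martin oxidation gives the mono-aldehyde F4.
   - Hosomi–Sakurai reaction of F4 with 25 gives the adduct F5, and acetylation gives the acetate F6.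
   - Direct Swern oxidation of the primary triethylsilyl ether of F6 delivers 27.

3. Step 12. The hindered amide may resist addition, or deprotonation may compete. The fallback sets out from 19 and comes back at 20, and it changes from acyl substitution to a redox sequence. Lithium amidotrihydroborate reduces 19 to the primary alcohol F7. Parikh–Doering oxidation gives the aldehyde F8. MeMgBr gives the secondary alcohol F9 as an epimer mixture. Dess–Martin oxidation (NaHCO3 buffer) then gives 20.

Further compounds
F1 | step 19 | γ-chloroallyl pinacolboronate aldehyde (Cl trans to CH2B) | C=C1CC[C@H](OC(C)=O)[C@](C)([C@@H](OC(C)=O)C[C@@H](OC(C)=O)/C(CB2OC(C)(C)C(C)(C)O2)=C\Cl)[C@H]1[C@@H]([C@@](O[Si](CC)(CC)CC)(C=O)[C@@H](C)CO[Si](C)(C)C(C)(C)C)OC(C)=O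
F2 | step 17 | 2-[(S)-1-(tert-butyldimethylsilyloxy)propan-2-yl]-2-(triethylsilyloxy)propane-1,3-diol | OCC(CO)(O[Si](CC)(CC)CC)[C@@H](C)CO[Si](C)(C)C(C)(C)C
F3 | step 17 | mono-TES ether (C7-OTES, C9-OH, C8 as in 27) | OC[C@@](O[Si](CC)(CC)CC)(CO[Si](CC)(CC)CC)[C@@H](C)CO[Si](C)(C)C(C)(C)C
F4 | step 17 | C9 mono-aldehyde | O=C[C@@](O[Si](CC)(CC)CC)(CO[Si](CC)(CC)CC)[C@@H](C)CO[Si](C)(C)C(C)(C)C
F5 | step 17 | Hosomi–Sakurai adduct with C7-OTES and 9-OH | C=C1CC[C@H](OC(C)=O)[C@](C)([C@@H](OC(C)=O)C[C@@H](OC(C)=O)C(CCl)=CCl)[C@H]1[C@@H]([C@@](O[Si](CC)(CC)CC)(CO[Si](CC)(CC)CC)[C@@H](C)CO[Si](C)(C)C(C)(C)C)O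
F6 | step 17 | 9-acetate of F5 | C=C1CC[C@H](OC(C)=O)[C@](C)([C@@H](OC(C)=O)C[C@@H](OC(C)=O)C(CCl)=CCl)[C@H]1[C@@H]([C@@](O[Si](CC)(CC)CC)(CO[Si](CC)(CC)CC)[C@@H](C)CO[Si](C)(C)C(C)(C)C)OC(C)=O
F7 | step 12 | primary alcohol from 19 | C[Si](C)(C)CC1=C[C@@](C)(CO)C(OC)=CC1
F8 | step 12 | C2 aldehyde | C[Si](C)(C)CC1=C[C@@](C)(C=O)C(OC)=CC1
F9 | step 12 | secondary alcohol (carbinol epimers) | C[Si](C)(C)CC1=C[C@@](C)(C(C)O)C(OC)=CC1
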